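**Retrosynthetic overview**

1. Feature: in the 1,2-dioxane ring (O1–O2–C3–C4–C5–C6) the two ring oxygens sit on C3 and C6, 1,4 to each other across C4–C5. That is the imprint of O2 added across a C3=C4–C5=C6 diene, so the ring is cut back to singlet oxygen plus an acyclic (3E,5Z)-diene (C1–C7).
2. Diene: C2 comes from the Roche ester, the 3E alkene from a formyl Wittig reaction, the 5Z trisubstituted alkene from a Still–Gennari olefination; C1–O is carried as TBDPS ether (large group for face bias), C7–O as acetate (removable by mild methanolysis).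
3. C7=C8 is cut by cross-metathesis into a C6-vinyl dioxane and a vinyl oxirane (C8–C12 plus cyclohexene) made from dihydro-β-ionone through Sharpless epoxidation of monocyclofarnesol. The cyclohexene is joined only after the photo-oxygenation, because singlet oxygen would consume it.
4. Ring order: cyclohexene bought; 1,2-dioxine ring closed in step 7 and saturated in step 8; oxirane closed in step 14 on the side branch; fragments joined in step 17, then C7=C8 reduction and C1 oxidation.

Key step: step 7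

Numbering: locants C1–C12 in the text follow the acid chain of the target (C1 acid carbon, C2 the CH(CH3), C3 and C6 the dioxane carbons with O2 on C3 and O1 on C6, C7/C8 the linker, C9/C10 the oxirane carbons). Descriptors in the names are CIP descriptors of each compound; the one at C6 changes from S to R in step 18 by ranking only.

Assumption: the face of the diene attacked in step 7 is predicted from a conformational model and is not secured by precedent on this substrate; the route plans a chromatographic separation of the two face isomers at 9 or 10.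

**Route**

Step 1
Reactants: 1 methyl (2S)-3-hydroxy-2-methylpropanoate (Roche ester)
Product: 2 methyl (2S)-3-[(tert-butyldiphenylsilyl)oxy]-2-methylpropanoate
Conditions: TBDPSCl, imidazole, DMF, 0 °C → rt
Reagents that add atoms: tert-butyl(chloro)diphenylsilane, CC(C)(C)[Si](Cl)(c1ccccc1)c1ccccc1
Why: Imidazole-promoted silylation of the primary alcohol (silyl ether formation) leaves the stereocentre untouched and installs the bulky group that later differentiates the two faces at C2.

Step 2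
Reactants: 2 methyl (2S)-3-[(tert-butyldiphenylsilyl)oxy]-2-methylpropanoate
Product: 3 (2S)-3-[(tert-butyldiphenylsilyl)oxy]-2-methylpropanal
Conditions: DIBAL-H (1.1 equiv), CH2Cl2, −78 °C; Rochelle salt work-up; used crude
Reagents that add atoms: none
Why: Partial ester reduction with DIBAL-H at −78 °C stops at the aluminium hemiacetal, which gives the aldehyde on work-up, and the α-stereocentre should hold if the crude aldehyde is used at once.

Step 3
Reactants: 3 (2S)-3-[(tert-butyldiphenylsilyl)oxy]-2-methylpropanal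
Product: 4 (2E,4R)-5-[(tert-butyldiphenylsilyl)oxy]-4-methylpent-2-enal
Conditions: Ph3P=CHCHO (1.2 equiv), toluene, 80 °C
Reagents that add atoms: (triphenylphosphoranylidene)acetaldehyde, O=CC=P(c1ccccc1)(c1ccccc1)c1ccccc1
Why: Wittig reaction with the stabilised formyl ylide should give the (E)-enal (future C3=C4), and the weakly basic ylide should not epimerise the α-centre.

Step 4
Reactants: 4 (2E,4R)-5-[(tert-butyldiphenylsilyl)oxy]-4-methylpent-2-enal; 5 ethyl 2-[bis(2,2,2-trifluoroethoxy)phosphoryl]propanoate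
Product: 6 ethyl (2Z,4E,6R)-7-[(tert-butyldiphenylsilyl)oxy]-2,6-dimethylhepta-2,4-dienoate
Conditions: 5, KHMDS, 18-crown-6, THF, −78 °C; then 4
Reagents that add atoms: none
Why: Still–Gennari olefination, in which the trifluoroethyl phosphonate with a dissociated potassium ion eliminates fast and irreversibly, should place the ester cis to C4 (Z), so that the future C7 is the inside group and the methyl the outside group on C6.

Step 5
Reactants: 6 ethyl (2Z,4E,6R)-7-[(tert-butyldiphenylsilyl)oxy]-2,6-dimethylhepta-2,4-dienoate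
Product: 7 (2Z,4E,6R)-7-[(tert-butyldiphenylsilyl)oxy]-2,6-dimethylhepta-2,4-dien-1-ol
Conditions: DIBAL-H (2.5 equiv), CH2Cl2, −78 °C
Reagents that add atoms: none
Why: DIBAL-H 1,2-reduction of the dienoate gives the allylic alcohol without touching the diene geometry or the silyl ether.

Step 6
Reactants: 7 (2Z,4E,6R)-7-[(tert-butyldiphenylsilyl)oxy]-2,6-dimethylhepta-2,4-dien-1-ol
Product: 8 (2Z,4E,6R)-7-[(tert-butyldiphenylsilyl)oxy]-2,6-dimethylhepta-2,4-dien-1-yl acetate (the (3E,5Z)-diene in target numbering)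
Conditions: Ac2O, pyridine, DMAP (cat.), CH2Cl2, 0 °C
Reagents that add atoms: acetic anhydride, CC(=O)OC(C)=O
Why: DMAP-catalysed acetylation masks C7–OH orthogonally to the silyl ether, and the electron-withdrawing acetate lowers the ene reactivity of the C7–H bonds and of the trisubstituted alkene in the next step.

Step 7
Reactants: 8 (2Z,4E,6R)-7-[(tert-butyldiphenylsilyl)oxy]-2,6-dimethylhepta-2,4-dien-1-yl acetate
Product: 9 [(3S,6S)-6-[(2S)-1-[(tert-butyldiphenylsilyl)oxy]propan-2-yl]-3-methyl-3,6-dihydro-1,2-dioxin-3-yl]methyl acetate (ring position 3 = target C6, position 6 = target C3; side chain cis to the ring methyl)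
Conditions: O2, tetraphenylporphyrin (cat.), hν (visible), CH2Cl2, −20 °C
Reagents that add atoms: dioxygen (as singlet oxygen), O=O
Why: Sensitised irradiation generates singlet oxygen, which adds to the s-cis conformer of the diene in a concerted suprafacial [4+2] cycloaddition that forms C3–O2 and C6–O1 together; the closest known reaction type is the 1,4-cycloaddition (hetero-Diels–Alder) of singlet oxygen to acyclic 1,3-dienes giving 3,6-dihydro-1,2-dioxines. The six-membered ring O1–O2–C3–C4=C5–C6 is closed by cycloaddition, the four diene carbons and both oxygen atoms becoming ring members. The C3/C6 relationship follows from the diene geometry: the outside groups (the C2 branch on the E terminus and the methyl on the Z terminus) end cis, as do the inside groups (C3–H and CH2OAc), which is the arrangement of the target. The absolute sense comes from C2: with C2–H eclipsing C3=C4, the CH2OTBDPS group covers one diene face and oxygen should add from the face of the small C2 methyl, which corresponds to the drawn isomer; the bias is only moderate in principle, so the other face isomer is removed by chromatography here or after step 8. The step needs [4+2] to win over the Schenck ene reaction and over stepwise perepoxide or zwitterion paths that would scramble the 5Z geometry; the substrate helps because the acetate deactivates the C7–H bonds and the trisubstituted alkene, the remaining allylic hydrogens sit on the lone C6 methyl and next to a disubstituted alkene, no other electron-rich alkene is present, and a non-polar aprotic medium with a low-energy sensitiser disfavours ionic intermediates and triplet isomerisation.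

Step 8
Reactants: 9 [(3S,6S)-6-[(2S)-1-[(tert-butyldiphenylsilyl)oxy]propan-2-yl]-3-methyl-3,6-dihydro-1,2-dioxin-3-yl]methyl acetate
Product: 10 [(3S,6S)-6-[(2S)-1-[(tert-butyldiphenylsilyl)oxy]propan-2-yl]-3-methyl-1,2-dioxan-3-yl]methyl acetate
Conditions: potassium azodicarboxylate, AcOH, CH2Cl2/MeOH, 0 °C → rt
Reagents that add atoms: none
Why: Diimide reduction transfers H2 to the cis ring alkene without cleaving the O–O bond, and the weakly acidic medium avoids the Kornblum–DeLaMare cleavage that amine bases would cause at the allylic peroxide C3–H.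

Step 9
Reactants: 10 [(3S,6S)-6-[(2S)-1-[(tert-butyldiphenylsilyl)oxy]propan-2-yl]-3-methyl-1,2-dioxan-3-yl]methyl acetate
Product: 11 [(3S,6S)-6-[(2S)-1-[(tert-butyldiphenylsilyl)oxy]propan-2-yl]-3-methyl-1,2-dioxan-3-yl]methanol
Conditions: K2CO3 (cat.), MeOH, 0 °C
Reagents that add atoms: none
Why: Base-catalysed transesterification removes the acetate, and the saturated dioxane (C3–H no longer allylic) and the TBDPS ether should tolerate catalytic carbonate in cold methanol.

Step 10
Reactants: 11 [(3S,6S)-6-[(2S)-1-[(tert-butyldiphenylsilyl)oxy]propan-2-yl]-3-methyl-1,2-dioxan-3-yl]methanol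
Product: 12 (3S,6S)-6-[(2S)-1-[(tert-butyldiphenylsilyl)oxy]propan-2-yl]-3-methyl-1,2-dioxane-3-carbaldehyde
Conditions: Dess–Martin periodinane, pyridine, CH2Cl2, 0 °C → rt
Reagents that add atoms: none
Why: Dess–Martin oxidation of the neopentyl primary alcohol runs under buffered, non-reducing conditions that dialkyl peroxides tolerate, and the aldehyde has no α-hydrogen to epimerise.

Step 11
Reactants: 12 (3S,6S)-6-[(2S)-1-[(tert-butyldiphenylsilyl)oxy]propan-2-yl]-3-methyl-1,2-dioxane-3-carbaldehyde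
Product: 13 tert-butyl{(2S)-2-[(3S,6S)-6-ethenyl-6-methyl-1,2-dioxan-3-yl]propoxy}diphenylsilane
Conditions: Ph3PCH3Br, KHMDS, THF, 0 °C; then 12, −78 → 0 °C
Reagents that add atoms: methyltriphenylphosphonium bromide, [Br-].C[P+](c1ccccc1)(c1ccccc1)c1ccccc1
Why: Wittig methylenation of a non-enolisable aldehyde with a preformed non-stabilised ylide at low temperature gives the C7=CH2 vinyl group, and saturated dialkyl peroxides are compatible with phosphorus ylides.

Step 12
Reactants: 14 dihydro-β-ionone, 4-(2,6,6-trimethylcyclohex-1-en-1-yl)butan-2-one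
Product: 15 ethyl (2E)-3-methyl-5-(2,6,6-trimethylcyclohex-1-en-1-yl)pent-2-enoate
Conditions: (EtO)2P(O)CH2CO2Et, NaH, THF, 0 °C → reflux; E isomer separated by chromatography
Reagents that add atoms: triethyl phosphonoacetate, CCOC(=O)CP(=O)(OCC)OCC
Why: Horner–Wadsworth–Emmons olefination of the methyl ketone should give mainly the (E)-trisubstituted enoate, and the minor Z isomer is removed by chromatography.

Step 13
Reactants: 15 ethyl (2E)-3-methyl-5-(2,6,6-trimethylcyclohex-1-en-1-yl)pent-2-enoate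
Product: 16 (2E)-3-methyl-5-(2,6,6-trimethylcyclohex-1-en-1-yl)pent-2-en-1-ol (monocyclofarnesol)
Conditions: DIBAL-H (2.5 equiv), CH2Cl2, −78 °C
Reagents that add atoms: none
Why: DIBAL-H 1,2-reduction of the enoate gives the (E)-allylic alcohol needed for directed epoxidation.

Step 14
Reactants: 16 (2E)-3-methyl-5-(2,6,6-trimethylcyclohex-1-en-1-yl)pent-2-en-1-ol
Product: 17 [(2S,3S)-3-methyl-3-[2-(2,6,6-trimethylcyclohex-1-en-1-yl)ethyl]oxiran-2-yl]methanol
Conditions: Ti(OiPr)4 (cat.), L-(+)-diethyl tartrate (cat.), t-BuOOH, 4 Å MS, CH2Cl2, −20 °C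
Reagents that add atoms: tert-butyl hydroperoxide, CC(C)(C)OO
Why: Sharpless asymmetric epoxidation delivers oxygen only to the alkene of the titanium-bound allylic alcohol (the tetrasubstituted cyclohexene is not bound), and L-(+)-tartrate should give the (2S,3S)-epoxy alcohol as with geraniol-type substrates, which sets C9 and C10.

Step 15
Reactants: 17 [(2S,3S)-3-methyl-3-[2-(2,6,6-trimethylcyclohex-1-en-1-yl)ethyl]oxiran-2-yl]methanol
Product: 18 (2R,3S)-3-methyl-3-[2-(2,6,6-trimethylcyclohex-1-en-1-yl)ethyl]oxirane-2-carbaldehyde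
Conditions: Dess–Martin periodinane, pyridine, CH2Cl2, 0 °C
Reagents that add atoms: none
Why: Buffered Dess–Martin oxidation gives the epoxy aldehyde, whose oxirane α-C–H is not readily enolised, so C9 should hold (the descriptor changes by ranking only).

Step 16
Reactants: 18 (2R,3S)-3-methyl-3-[2-(2,6,6-trimethylcyclohex-1-en-1-yl)ethyl]oxirane-2-carbaldehyde
Product: 19 (2S,3S)-3-ethenyl-2-methyl-2-[2-(2,6,6-trimethylcyclohex-1-en-1-yl)ethyl]oxirane
Conditions: Ph3PCH3Br, KHMDS, THF, 0 °C; then 18, −78 → 0 °C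
Reagents that add atoms: methyltriphenylphosphonium bromide, [Br-].C[P+](c1ccccc1)(c1ccccc1)c1ccccc1
Why: Wittig methylenation of an α,β-epoxy aldehyde at low temperature gives the vinyl oxirane without opening the epoxide.

Step 17
Reactants: 13 tert-butyl{(2S)-2-[(3S,6S)-6-ethenyl-6-methyl-1,2-dioxan-3-yl]propoxy}diphenylsilane; 19 (2S,3S)-3-ethenyl-2-methyl-2-[2-(2,6,6-trimethylcyclohex-1-en-1-yl)ethyl]oxirane (3 equiv)
Product: 20 tert-butyl{(2S)-2-[(3S,6S)-6-methyl-6-{(E)-2-[(2S,3S)-3-methyl-3-[2-(2,6,6-trimethylcyclohex-1-en-1-yl)ethyl]oxiran-2-yl]ethenyl}-1,2-dioxan-3-yl]propoxy}diphenylsilane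
Conditions: Hoveyda–Grubbs II catalyst (10 mol %), CH2Cl2, 40 °C, argon sparge
Reagents that add atoms: none
Why: Olefin cross-metathesis joins a quaternary-allylic vinyl group that does not homodimerise with a slowly dimerising vinyl oxirane used in excess; the tetrasubstituted cyclohexene is inert to the ruthenium carbene, dialkyl peroxides are tolerated, and the alkene geometry is irrelevant because the bond is reduced next.

Step 18
Reactants: 20 tert-butyl{(2S)-2-[(3S,6S)-6-methyl-6-{(E)-2-[(2S,3S)-3-methyl-3-[2-(2,6,6-trimethylcyclohex-1-en-1-yl)ethyl]oxiran-2-yl]ethenyl}-1,2-dioxan-3-yl]propoxy}diphenylsilane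
Product: 21 tert-butyl{(2S)-2-[(3S,6R)-6-methyl-6-{2-[(2S,3S)-3-methyl-3-[2-(2,6,6-trimethylcyclohex-1-en-1-yl)ethyl]oxiran-2-yl]ethyl}-1,2-dioxan-3-yl]propoxy}diphenylsilane
Conditions: 2-nitrobenzenesulfonyl hydrazide (large excess, in portions), Et3N, CH2Cl2, rt
Reagents that add atoms: none
Why: Diimide generated without acid reduces the 1,2-disubstituted C7=C8 alkene, while the tetrasubstituted cyclohexene, the O–O bond and the acid-sensitive allylic oxirane are not attacked, and excess reagent compensates for the hindrance next to C6.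

Step 19
Reactants: 21 tert-butyl{(2S)-2-[(3S,6R)-6-methyl-6-{2-[(2S,3S)-3-methyl-3-[2-(2,6,6-trimethylcyclohex-1-en-1-yl)ethyl]oxiran-2-yl]ethyl}-1,2-dioxan-3-yl]propoxy}diphenylsilane
Product: 22 (2S)-2-[(3S,6R)-6-methyl-6-{2-[(2S,3S)-3-methyl-3-[2-(2,6,6-trimethylcyclohex-1-en-1-yl)ethyl]oxiran-2-yl]ethyl}-1,2-dioxan-3-yl]propan-1-ol
Conditions: TBAF, AcOH (1:1), THF, 0 °C → rt
Reagents that add atoms: none
Why: Fluoride cleavage of the silyl ether, buffered with acetic acid, exposes neither the peroxide C3–H to strong base nor the trisubstituted oxirane to strong acid.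

Step 20
Reactants: 22 (2S)-2-[(3S,6R)-6-methyl-6-{2-[(2S,3S)-3-methyl-3-[2-(2,6,6-trimethylcyclohex-1-en-1-yl)ethyl]oxiran-2-yl]ethyl}-1,2-dioxan-3-yl]propan-1-ol
Product: 23 (2R)-2-[(3S,6R)-6-methyl-6-{2-[(2S,3S)-3-methyl-3-[2-(2,6,6-trimethylcyclohex-1-en-1-yl)ethyl]oxiran-2-yl]ethyl}-1,2-dioxan-3-yl]propanal
Conditions: Dess–Martin periodinane, pyridine, CH2Cl2, 0 °C; used crude
Reagents that add atoms: none
Why: Buffered Dess–Martin oxidation gives the β-peroxy aldehyde, which is taken on at once so that C2 neither epimerises nor loses the peroxide by β-elimination (the descriptor at C2 changes by ranking only).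

Step 21
Reactants: 23 (2R)-2-[(3S,6R)-6-methyl-6-{2-[(2S,3S)-3-methyl-3-[2-(2,6,6-trimethylcyclohex-1-en-1-yl)ethyl]oxiran-2-yl]ethyl}-1,2-dioxan-3-yl]propanal
Product: 24 (2R)-2-[(3S,6R)-6-methyl-6-{2-[(2S,3S)-3-methyl-3-[2-(2,6,6-trimethylcyclohex-1-en-1-yl)ethyl]oxiran-2-yl]ethyl}-1,2-dioxan-3-yl]propanoic acid (CNP0204283.1)
Conditions: NaClO2, NaH2PO4, 2-methyl-2-butene (large excess), t-BuOH/H2O, 0 °C
Reagents that add atoms: sodium chlorite, [Na+].[O-]Cl=O
Why: Pinnick oxidation converts the aldehyde to the acid without enolisation, a large excess of 2-methyl-2-butene intercepts hypochlorous acid before it reaches the tetrasubstituted cyclohexene, and the phosphate buffer is mild enough for the oxirane.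

**Compound list**

1 | methyl (2S)-3-hydroxy-2-methylpropanoate (Roche ester) | COC(=O)[C@@H](C)CO | starting material
2 | methyl (2S)-3-[(tert-butyldiphenylsilyl)oxy]-2-methylpropanoate | COC(=O)[C@@H](C)CO[Si](c1ccccc1)(c1ccccc1)C(C)(C)C | intermediate
3 | (2S)-3-[(tert-butyldiphenylsilyl)oxy]-2-methylpropanal | O=C[C@@H](C)CO[Si](c1ccccc1)(c1ccccc1)C(C)(C)C | intermediate
4 | (2E,4R)-5-[(tert-butyldiphenylsilyl)oxy]-4-methylpent-2-enal | O=C/C=C/[C@@H](C)CO[Si](c1ccccc1)(c1ccccc1)C(C)(C)C | intermediate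
5 | ethyl 2-[bis(2,2,2-trifluoroethoxy)phosphoryl]propanoate | CCOC(=O)C(C)P(=O)(OCC(F)(F)F)OCC(F)(F)F | starting material
6 | ethyl (2Z,4E,6R)-7-[(tert-butyldiphenylsilyl)oxy]-2,6-dimethylhepta-2,4-dienoate | CCOC(=O)/C(C)=C\C=C\[C@@H](C)CO[Si](c1ccccc1)(c1ccccc1)C(C)(C)C | intermediate
7 | (2Z,4E,6R)-7-[(tert-butyldiphenylsilyl)oxy]-2,6-dimethylhepta-2,4-dien-1-ol | OC/C(C)=C\C=C\[C@@H](C)CO[Si](c1ccccc1)(c1ccccc1)C(C)(C)C | intermediate
8 | (2Z,4E,6R)-7-[(tert-butyldiphenylsilyl)oxy]-2,6-dimethylhepta-2,4-dien-1-yl acetate | CC(=O)OC/C(C)=C\C=C\[C@@H](C)CO[Si](c1ccccc1)(c1ccccc1)C(C)(C)C | intermediate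
9 | [(3S,6S)-6-[(2S)-1-[(tert-butyldiphenylsilyl)oxy]propan-2-yl]-3-methyl-3,6-dihydro-1,2-dioxin-3-yl]methyl acetate | CC(=O)OC[C@]1(C)C=C[C@@H]([C@@H](C)CO[Si](c2ccccc2)(c2ccccc2)C(C)(C)C)OO1 | intermediate
10 | [(3S,6S)-6-[(2S)-1-[(tert-butyldiphenylsilyl)oxy]propan-2-yl]-3-methyl-1,2-dioxan-3-yl]methyl acetate | CC(=O)OC[C@]1(C)CC[C@@H]([C@@H](C)CO[Si](c2ccccc2)(c2ccccc2)C(C)(C)C)OO1 | intermediate
11 | [(3S,6S)-6-[(2S)-1-[(tert-butyldiphenylsilyl)oxy]propan-2-yl]-3-methyl-1,2-dioxan-3-yl]methanol | OC[C@]1(C)CC[C@@H]([C@@H](C)CO[Si](c2ccccc2)(c2ccccc2)C(C)(C)C)OO1 | intermediate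
12 | (3S,6S)-6-[(2S)-1-[(tert-butyldiphenylsilyl)oxy]propan-2-yl]-3-methyl-1,2-dioxane-3-carbaldehyde | O=C[C@]1(C)CC[C@@H]([C@@H](C)CO[Si](c2ccccc2)(c2ccccc2)C(C)(C)C)OO1 | intermediate
13 | tert-butyl{(2S)-2-[(3S,6S)-6-ethenyl-6-methyl-1,2-dioxan-3-yl]propoxy}diphenylsilane | C=C[C@]1(C)CC[C@@H]([C@@H](C)CO[Si](c2ccccc2)(c2ccccc2)C(C)(C)C)OO1 | intermediate
14 | dihydro-β-ionone, 4-(2,6,6-trimethylcyclohex-1-en-1-yl)butan-2-one | CC(=O)CCC1=C(C)CCCC1(C)C | starting material
15 | ethyl (2E)-3-methyl-5-(2,6,6-trimethylcyclohex-1-en-1-yl)pent-2-enoate | CCOC(=O)/C=C(\C)CCC1=C(C)CCCC1(C)C | intermediate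
16 | (2E)-3-methyl-5-(2,6,6-trimethylcyclohex-1-en-1-yl)pent-2-en-1-ol (monocyclofarnesol) | OC/C=C(\C)CCC1=C(C)CCCC1(C)C | intermediate
17 | [(2S,3S)-3-methyl-3-[2-(2,6,6-trimethylcyclohex-1-en-1-yl)ethyl]oxiran-2-yl]methanol | CC1=C(CC[C@]2(C)O[C@H]2CO)C(C)(C)CCC1 | intermediate
18 | (2R,3S)-3-methyl-3-[2-(2,6,6-trimethylcyclohex-1-en-1-yl)ethyl]oxirane-2-carbaldehyde | CC1=C(CC[C@]2(C)O[C@H]2C=O)C(C)(C)CCC1 | intermediate
19 | (2S,3S)-3-ethenyl-2-methyl-2-[2-(2,6,6-trimethylcyclohex-1-en-1-yl)ethyl]oxirane | CC1=C(CC[C@]2(C)O[C@H]2C=C)C(C)(C)CCC1 | intermediate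
20 | tert-butyl{(2S)-2-[(3S,6S)-6-methyl-6-{(E)-2-[(2S,3S)-3-methyl-3-[2-(2,6,6-trimethylcyclohex-1-en-1-yl)ethyl]oxiran-2-yl]ethenyl}-1,2-dioxan-3-yl]propoxy}diphenylsilane | CC1=C(CC[C@]2(C)O[C@H]2/C=C/[C@]3(C)CC[C@@H]([C@@H](C)CO[Si](c4ccccc4)(c4ccccc4)C(C)(C)C)OO3)C(C)(C)CCC1 | intermediate
21 | tert-butyl{(2S)-2-[(3S,6R)-6-methyl-6-{2-[(2S,3S)-3-methyl-3-[2-(2,6,6-trimethylcyclohex-1-en-1-yl)ethyl]oxiran-2-yl]ethyl}-1,2-dioxan-3-yl]propoxy}diphenylsilane | CC1=C(CC[C@]2(C)O[C@H]2CC[C@]3(C)CC[C@@H]([C@@H](C)CO[Si](c4ccccc4)(c4ccccc4)C(C)(C)C)OO3)C(C)(C)CCC1 | intermediate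
22 | (2S)-2-[(3S,6R)-6-methyl-6-{2-[(2S,3S)-3-methyl-3-[2-(2,6,6-trimethylcyclohex-1-en-1-yl)ethyl]oxiran-2-yl]ethyl}-1,2-dioxan-3-yl]propan-1-ol | CC1=C(CC[C@]2(C)O[C@H]2CC[C@]3(C)CC[C@@H]([C@@H](C)CO)OO3)C(C)(C)CCC1 | intermediate
23 | (2R)-2-[(3S,6R)-6-methyl-6-{2-[(2S,3S)-3-methyl-3-[2-(2,6,6-trimethylcyclohex-1-en-1-yl)ethyl]oxiran-2-yl]ethyl}-1,2-dioxan-3-yl]propanal | CC1=C(CC[C@]2(C)O[C@H]2CC[C@]3(C)CC[C@@H]([C@@H](C)C=O)OO3)C(C)(C)CCC1 | intermediate
24 | (2R)-2-[(3S,6R)-6-methyl-6-{2-[(2S,3S)-3-methyl-3-[2-(2,6,6-trimethylcyclohex-1-en-1-yl)ethyl]oxiran-2-yl]ethyl}-1,2-dioxan-3-yl]propanoic acid (CNP0204283.1) | CC1=C(CC[C@]2(C)O[C@H]2CC[C@]2(C)CC[C@@H]([C@@H](C)C(=O)O)OO2)C(C)(C)CCC1 | target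

**Step count and risks**

Total step count: 21. Longest linear sequence: 16 (steps 1–11, then 17–21); the side branch is steps 12–16.

Steps most likely to fail:

1. Step 7 (photo-oxygenation). The s-cis conformer is penalised by the inside CH2OAc group, so the ene reaction at the C6 methyl, loss of the 5Z geometry through open intermediates, or weak face selection at C2 may erode the wanted isomer. The fallback builds the ring stepwise; it sets out from aldehyde 3 and comes back at alcohol 11. Felkin–Anh addition of (3-methylbut-3-en-1-yl)magnesium bromide to 3 should give mainly the 2,3-syn alcohol, (2S,3S)-1-[(tert-butyldiphenylsilyl)oxy]-2,6-dimethylhept-6-en-3-ol F1, whose C3–O already has the target's sense. Appel bromination (CBr4, PPh3) should give, with inversion, the bromide tert-butyl{[(2S,3R)-3-bromo-2,6-dimethylhept-6-en-1-yl]oxy}diphenylsilane F2. mCPBA epoxidises the 1,1-disubstituted alkene to the oxirane tert-butyl{[(2S,3R)-3-bromo-2-methyl-5-[(2R)-2-methyloxiran-2-yl]pentyl]oxy}diphenylsilane F3, formed without control together with its oxirane epimer. Phosphomolybdic-acid-catalysed perhydrolysis with ethereal H2O2 opens the oxirane at the tertiary carbon to the β-hydroxy hydroperoxide (2S,5R,6S)-5-bromo-7-[(tert-butyldiphenylsilyl)oxy]-2-hydroperoxy-2,6-dimethylheptan-1-ol F4. CsOH in DMF then closes the dioxane by 6-exo-tet displacement of bromide with a second inversion at C3, to give 11 after separation from its C6 epimer.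

2. Step 17 (cross-metathesis). The ruthenium carbene may engage the quaternary-allylic vinyl group too slowly, so that only dimerisation of 19 and catalyst decay are seen. The fallback is a relay metathesis; it sets out from aldehyde 12 and comes back at 20. Wittig reaction of 12 with the ylide of (hex-5-en-1-yl)triphenylphosphonium bromide gives the relay diene tert-butyl{(2S)-2-[(3S,6S)-6-[(1Z)-hepta-1,6-dien-1-yl]-6-methyl-1,2-dioxan-3-yl]propoxy}diphenylsilane F5. With the same catalyst and 19, the carbene loads on the unhindered terminal alkene of F5, ring-closes with loss of cyclopentene and thereby places the ruthenium alkylidene directly on C7, where it is captured by 19 to give 20.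

3. Step 21 (with step 20, final oxidation). Hypochlorite that escapes the scavenger may chlorinate the cyclohexene, the buffer may open the oxirane, or the β-peroxy aldehyde may epimerise or eliminate before it is oxidised. The fallback brings C1 to the acid before the cyclohexene and the oxirane are attached; it sets out from 13 and comes back at 24. TBAF/AcOH gives the alcohol (2S)-2-[(3S,6S)-6-ethenyl-6-methyl-1,2-dioxan-3-yl]propan-1-ol F6, Dess–Martin oxidation the aldehyde (2R)-2-[(3S,6S)-6-ethenyl-6-methyl-1,2-dioxan-3-yl]propanal F7, and Pinnick oxidation, now with only a monosubstituted alkene present, the acid (2R)-2-[(3S,6S)-6-ethenyl-6-methyl-1,2-dioxan-3-yl]propanoic acid F8. Cross-metathesis of F8 with 19 (ruthenium carbenes tolerate free carboxylic acids) gives the unsaturated acid (2R)-2-[(3S,6S)-6-methyl-6-{(E)-2-[(2S,3S)-3-methyl-3-[2-(2,6,6-trimethylcyclohex-1-en-1-yl)ethyl]oxiran-2-yl]ethenyl}-1,2-dioxan-3-yl]propanoic acid F9, and diimide (2-nitrobenzenesulfonyl hydrazide, excess Et3N) reduces C7=C8 to give 24.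

Further compounds
F1 | step 7 | (2S,3S)-1-[(tert-butyldiphenylsilyl)oxy]-2,6-dimethylhept-6-en-3-ol | CC(=C)CC[C@H](O)[C@@H](C)CO[Si](c1ccccc1)(c1ccccc1)C(C)(C)C
F2 | step 7 | tert-butyl{[(2S,3R)-3-bromo-2,6-dimethylhept-6-en-1-yl]oxy}diphenylsilane | CC(=C)CC[C@@H](Br)[C@@H](C)CO[Si](c1ccccc1)(c1ccccc1)C(C)(C)C
F3 | step 7 | tert-butyl{[(2S,3R)-3-bromo-2-methyl-5-[(2R)-2-methyloxiran-2-yl]pentyl]oxy}diphenylsilane | C[C@]1(CO1)CC[C@@H](Br)[C@@H](C)CO[Si](c2ccccc2)(c2ccccc2)C(C)(C)C
F4 | step 7 | (2S,5R,6S)-5-bromo-7-[(tert-butyldiphenylsilyl)oxy]-2-hydroperoxy-2,6-dimethylheptan-1-ol | OC[C@](OO)(C)CC[C@@H](Br)[C@@H](C)CO[Si](c1ccccc1)(c1ccccc1)C(C)(C)C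
F5 | step 17 | tert-butyl{(2S)-2-[(3S,6S)-6-[(1Z)-hepta-1,6-dien-1-yl]-6-methyl-1,2-dioxan-3-yl]propoxy}diphenylsilane | C=CCCC/C=C\[C@]1(C)CC[C@@H]([C@@H](C)CO[Si](c2ccccc2)(c2ccccc2)C(C)(C)C)OO1
F6 | step 21 | (2S)-2-[(3S,6S)-6-ethenyl-6-methyl-1,2-dioxan-3-yl]propan-1-ol | C=C[C@]1(C)CC[C@@H]([C@@H](C)CO)OO1
F7 | step 21 | (2R)-2-[(3S,6S)-6-ethenyl-6-methyl-1,2-dioxan-3-yl]propanal | C=C[C@]1(C)CC[C@@H]([C@@H](C)C=O)OO1
F8 | step 21 | (2R)-2-[(3S,6S)-6-ethenyl-6-methyl-1,2-dioxan-3-yl]propanoic acid | C=C[C@]1(C)CC[C@@H]([C@@H](C)C(=O)O)OO1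
F9 | step 21 | (2R)-2-[(3S,6S)-6-methyl-6-{(E)-2-[(2S,3S)-3-methyl-3-[2-(2,6,6-trimethylcyclohex-1-en-1-yl)ethyl]oxiran-2-yl]ethenyl}-1,2-dioxan-3-yl]propanoic acid | CC1=C(CC[C@]2(C)O[C@H]2/C=C/[C@]3(C)CC[C@@H]([C@@H](C)C(=O)O)OO3)C(C)(C)CCC1
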